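**Retrosynthetic overview**
1. Target 13 comes from trans-diester 12 by one hydride reduction that makes both primary alcohols (C9 and C9'); 12 comes from cis-diester 11 by epimerisation at C3 (lignan C8).
2. Ring B (the dihydrofuran, the only ring formed; both benzene rings are bought) comes from the achiral aryl diazoacetate 10 by a catalyst-controlled intramolecular carbene C–H insertion that makes the C2–C3 bond (lignan C7–C8) and both stereocentres.
3. Enabling feature: the ether methylene O1–C2H2–Ar, whose C–H bonds are activated by the O1 lone pair and the trimethoxyphenyl ring, lies 1,5 to the carbene carbon C3, which sits on C3a of ring A ortho to C7a–O1, so a five-membered transition state is available.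
4. 10 comes from aryl iodide 5 (Negishi–Reformatsky arylation, then diazo transfer); 5 comes from 5-iodovanillin 1, 3,4,5-trimethoxybenzyl chloride 2 and Wittig reagent 4.

Key step: step 5

Assumption: locants C2, C3, C3a, C7a are benzofuran numbering (C2 = lignan C7, C3 = lignan C8); the S-configured catalyst Rh2(S-PTAD)4, dirhodium tetrakis[(S)-(1-adamantyl)(phthalimido)acetate], is assumed by analogy with simpler benzyl ethers to deliver the 2R series, and its mirror image Rh2(R-PTAD)4 would be used otherwise.

**Route**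

Step 1
Reactants: 1 5-iodovanillin (4-hydroxy-3-iodo-5-methoxybenzaldehyde); 2 3,4,5-trimethoxybenzyl chloride
Product: 3 3-iodo-5-methoxy-4-[(3,4,5-trimethoxybenzyl)oxy]benzaldehyde
Conditions: K2CO3, NaI (cat.), DMF, 60 °C
Reagents that add atoms: 3,4,5-trimethoxybenzyl chloride (2), COc1cc(CCl)cc(OC)c1OC
Why: Williamson ether synthesis, in which the acidic phenoxide of 1 is alkylated by the reactive benzylic chloride under iodide catalysis while the aldehyde and the aryl iodide are inert to carbonate.

Step 2
Reactants: 3 3-iodo-5-methoxy-4-[(3,4,5-trimethoxybenzyl)oxy]benzaldehyde; 4 methyl (triphenylphosphoranylidene)acetate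
Product: 5 methyl (E)-3-{3-iodo-5-methoxy-4-[(3,4,5-trimethoxybenzyl)oxy]phenyl}prop-2-enoate
Conditions: toluene, 80 °C
Reagents that add atoms: methyl (triphenylphosphoranylidene)acetate (4), COC(=O)C=P(c1ccccc1)(c1ccccc1)c1ccccc1
Why: Wittig olefination with a stabilised ylide, which reacts only with the aldehyde and should give the E-acrylate as such ylides do with aromatic aldehydes.

Step 3
Reactants: 5 methyl (E)-3-{3-iodo-5-methoxy-4-[(3,4,5-trimethoxybenzyl)oxy]phenyl}prop-2-enoate; 6 methyl bromoacetate
Product: 8 methyl (E)-3-{3-methoxy-5-(2-methoxy-2-oxoethyl)-4-[(3,4,5-trimethoxybenzyl)oxy]phenyl}prop-2-enoate, via Reformatsky reagent 7 (not isolated)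
Conditions: 6, Zn dust, TMSCl (cat.), THF, 40 °C; then 5, Pd2(dba)3 (2.5 mol %), XPhos (10 mol %), THF, 60 °C
Reagents that add atoms: methyl bromoacetate (6), COC(=O)CBr, used as its zinc reagent 7, COC(=O)C[Zn]Br
Why: Negishi cross-coupling of a Reformatsky reagent, in which oxidative addition at the carbon–iodine bond, transmetalation from zinc and reductive elimination install the acetate carbon, the mild zinc enolate leaving the acrylate, the esters and the benzyl ether untouched.

Step 4
Reactants: 8 methyl (E)-3-{3-methoxy-5-(2-methoxy-2-oxoethyl)-4-[(3,4,5-trimethoxybenzyl)oxy]phenyl}prop-2-enoate; 9 4-acetamidobenzenesulfonyl azide (p-ABSA)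
Product: 10 methyl (E)-3-{3-(1-diazo-2-methoxy-2-oxoethyl)-5-methoxy-4-[(3,4,5-trimethoxybenzyl)oxy]phenyl}prop-2-enoate
Conditions: p-ABSA, DBU, MeCN, 0 °C to rt
Reagents that add atoms: 4-acetamidobenzenesulfonyl azide (9), CC(=O)Nc1ccc(cc1)S(=O)(=O)N=[N+]=[N-]
Why: Regitz diazo transfer, in which DBU deprotonates the only acidic position, the aryl- and ester-activated methylene, and the sulfonyl azide hands over N2.

Step 5
Reactants: 10 methyl (E)-3-{3-(1-diazo-2-methoxy-2-oxoethyl)-5-methoxy-4-[(3,4,5-trimethoxybenzyl)oxy]phenyl}prop-2-enoate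
Product: 11 methyl (2R,3S)-7-methoxy-5-[(E)-3-methoxy-3-oxoprop-1-en-1-yl]-2-(3,4,5-trimethoxyphenyl)-2,3-dihydro-1-benzofuran-3-carboxylate (cis)
Conditions: Rh2(S-PTAD)4 (1 mol %), toluene, −60 °C, slow addition of 10, 4 Å MS
Reagents that add atoms: none
Why: The dirhodium tetracarboxylate takes N2 from 10 to give a catalyst-bound donor/acceptor carbene, whose electrophilic carbon (the future C3) inserts into the hydridic benzylic ether C–H bond in a concerted, asynchronous three-centre transition state stabilised by the ether oxygen and the trimethoxyphenyl ring. The closest known reaction type is the enantioselective intramolecular 1,5 C–H insertion of aryl diazoacetates into benzyl ether C–H bonds under chiral dirhodium carboxylate catalysis, which is established for cis-2-aryl-2,3-dihydrobenzofuran-3-carboxylates. Ring B closes by 1,5-insertion through a five-membered cyclic transition state, the new C2–C3 and C3–H bonds forming on the same face of the carbene. C2 is set by the chiral pocket of the phthalimido carboxylate ligands, which selects one of the two enantiotopic benzylic hydrogens, and C3 follows from the compact insertion geometry that places aryl and ester cis, so the (2R,3S) isomer should form. The step needs chemoselectivity for the intramolecular insertion over attack on the acrylate and over carbene dimerisation; the electron-poor trans-disubstituted alkene is a poor partner for an electrophilic carbene, the target C–H bond is doubly activated and held five atoms away, and slow addition at low temperature keeps the diazo ester dilute.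

Step 6
Reactants: 11 methyl (2R,3S)-7-methoxy-5-[(E)-3-methoxy-3-oxoprop-1-en-1-yl]-2-(3,4,5-trimethoxyphenyl)-2,3-dihydro-1-benzofuran-3-carboxylate
Product: 12 methyl (2R,3R)-7-methoxy-5-[(E)-3-methoxy-3-oxoprop-1-en-1-yl]-2-(3,4,5-trimethoxyphenyl)-2,3-dihydro-1-benzofuran-3-carboxylate (trans)
Conditions: NaOMe (0.3 equiv), MeOH/THF, 0 °C to rt
Reagents that add atoms: none
Why: Base-mediated epimerisation through the C3 ester enolate should give the thermodynamically preferred trans isomer while the non-acidic C2 keeps its configuration, and ring opening by β-elimination is disfavoured because the enolate π system is orthogonal to the in-plane C2–O1 bond (the reverse of a 5-endo-trig closure).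

Step 7
Reactants: 12 methyl (2R,3R)-7-methoxy-5-[(E)-3-methoxy-3-oxoprop-1-en-1-yl]-2-(3,4,5-trimethoxyphenyl)-2,3-dihydro-1-benzofuran-3-carboxylate
Product: 13 (E)-3-[(2R,3S)-3-(hydroxymethyl)-7-methoxy-2-(3,4,5-trimethoxyphenyl)-2,3-dihydro-1-benzofuran-5-yl]prop-2-en-1-ol (the target)
Conditions: i-Bu2AlH (6 equiv), CH2Cl2, −78 to −20 °C; aq. potassium sodium tartrate
Reagents that add atoms: none
Why: Hydride reduction of both methyl esters with i-Bu2AlH, which should reduce the unsaturated ester by 1,2-addition to the allylic alcohol and the C3 ester to the primary alcohol at low temperature without touching either stereocentre (the C3 descriptor changes from R to S only through the priority rules).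

**Compound list**
1 | 5-iodovanillin (4-hydroxy-3-iodo-5-methoxybenzaldehyde) | COc1cc(C=O)cc(I)c1O | starting material
2 | 3,4,5-trimethoxybenzyl chloride | COc1cc(CCl)cc(OC)c1OC | starting material
3 | 3-iodo-5-methoxy-4-[(3,4,5-trimethoxybenzyl)oxy]benzaldehyde | COc1cc(C=O)cc(I)c1OCc1cc(OC)c(OC)c(OC)c1 | intermediate
4 | methyl (triphenylphosphoranylidene)acetate | COC(=O)C=P(c1ccccc1)(c1ccccc1)c1ccccc1 | starting material
5 | methyl (E)-3-{3-iodo-5-methoxy-4-[(3,4,5-trimethoxybenzyl)oxy]phenyl}prop-2-enoate | COC(=O)/C=C/c1cc(I)c(OCc2cc(OC)c(OC)c(OC)c2)c(OC)c1 | intermediate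
6 | methyl bromoacetate | COC(=O)CBr | starting material
7 | bromo(2-methoxy-2-oxoethyl)zinc (Reformatsky reagent) | COC(=O)C[Zn]Br | intermediate
8 | methyl (E)-3-{3-methoxy-5-(2-methoxy-2-oxoethyl)-4-[(3,4,5-trimethoxybenzyl)oxy]phenyl}prop-2-enoate | COC(=O)/C=C/c1cc(CC(=O)OC)c(OCc2cc(OC)c(OC)c(OC)c2)c(OC)c1 | intermediate
9 | 4-acetamidobenzenesulfonyl azide (p-ABSA) | CC(=O)Nc1ccc(cc1)S(=O)(=O)N=[N+]=[N-] | starting material
10 | methyl (E)-3-{3-(1-diazo-2-methoxy-2-oxoethyl)-5-methoxy-4-[(3,4,5-trimethoxybenzyl)oxy]phenyl}prop-2-enoate | COC(=O)/C=C/c1cc(C(=[N+]=[N-])C(=O)OC)c(OCc2cc(OC)c(OC)c(OC)c2)c(OC)c1 | intermediate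
11 | methyl (2R,3S)-7-methoxy-5-[(E)-3-methoxy-3-oxoprop-1-en-1-yl]-2-(3,4,5-trimethoxyphenyl)-2,3-dihydro-1-benzofuran-3-carboxylate (cis) | COc1cc([C@@H]2Oc3c(OC)cc(/C=C/C(=O)OC)cc3[C@@H]2C(=O)OC)cc(OC)c1OC | intermediate
12 | methyl (2R,3R)-7-methoxy-5-[(E)-3-methoxy-3-oxoprop-1-en-1-yl]-2-(3,4,5-trimethoxyphenyl)-2,3-dihydro-1-benzofuran-3-carboxylate (trans) | COc1cc([C@@H]2Oc3c(OC)cc(/C=C/C(=O)OC)cc3[C@H]2C(=O)OC)cc(OC)c1OC | intermediate
13 | (E)-3-[(2R,3S)-3-(hydroxymethyl)-7-methoxy-2-(3,4,5-trimethoxyphenyl)-2,3-dihydro-1-benzofuran-5-yl]prop-2-en-1-ol | COc1cc([C@@H]2Oc3c(OC)cc(/C=C/CO)cc3[C@H]2CO)cc(OC)c1OC | target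

**Step count**
Total steps: 7. Longest linear sequence: 7 (1 to 13).

**Steps most likely to fail**

1. Step 5 (key step). The catalyst may discriminate poorly between the two enantiotopic benzylic hydrogens, because the ortho-methoxy group and the bulky trimethoxybenzyl group crowd its pocket. Part of the material may also close directly to the trans isomer with a different enantiomeric preference, so that enantiopurity is eroded after epimerisation. The fallback moves stereocontrol to a covalently bound lactamide auxiliary paired with a prolinate catalyst, a combination known to give trans-2-aryl-dihydrobenzofuran-3-carboxylates directly from closely related 7-methoxy substrates. It sets out from diester 8. Saponification (LiOH, THF/H2O) should give (E)-3-{3-(carboxymethyl)-5-methoxy-4-[(3,4,5-trimethoxybenzyl)oxy]phenyl}prop-2-enoic acid F2. Both acid groups would be esterified (EDC·HCl, DMAP, CH2Cl2) with 1-[(2R)-2-hydroxypropanoyl]pyrrolidine F1, itself made from methyl (R)-lactate and pyrrolidine, to give bis(lactamide) diester F3. Diazo transfer (p-ABSA, DBU, MeCN) should give diazo bis(lactamide) diester F4. Rh2(DOSP)4, dirhodium tetrakis[N-(4-dodecylphenylsulfonyl)prolinate], used as whichever enantiomer is matched to the auxiliary, in CH2Cl2 should then close it to trans-(2R,3R) dihydrobenzofuran bis(lactamide) diester F5. The (R)-auxiliary is assumed to be the one for the 2R series; its mirror image would be taken otherwise. Methanolysis (NaOMe, MeOH) should remove both auxiliaries and return to the route at 12.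

2. Step 3. Transmetalation at the ortho-substituted aryl–palladium intermediate may be slow, which would open the way to protodeiodination or to cyclisation onto the trimethoxyphenyl ring by direct arylation. The fallback sets out from iodide 5 and uses the direct palladium-catalysed cross-coupling of an aryl iodide with a diazoacetate, in which the diazo C–H bond is arylated and the diazo group is kept. The reagent is methyl diazoacetate F6, made beforehand from glycine methyl ester hydrochloride and NaNO2; conditions are Pd(PPh3)4 (cat.), Ag2CO3, Et3N, toluene, rt. This bypasses 8 and returns to the route at diazo ester 10.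

3. Step 6. The C3 enolate may expel the phenoxide (ring opening by β-elimination), which would erase the C2 configuration, or equilibration may stop short of completion. The fallback equilibrates at the aldehyde oxidation level, where much weaker base suffices. It sets out from cis-diester 11. Reduction with i-Bu2AlH (CH2Cl2, −78 °C) should give (E)-3-[(2R,3R)-3-(hydroxymethyl)-7-methoxy-2-(3,4,5-trimethoxyphenyl)-2,3-dihydro-1-benzofuran-5-yl]prop-2-en-1-ol, cis-diol F7. Oxidation of both alcohols (Dess–Martin periodinane, NaHCO3, CH2Cl2) should give cis-dialdehyde F8. A catalytic amount of Et3N in CH2Cl2 at rt should equilibrate C3 to trans-dialdehyde F9. Reduction (NaBH4, CeCl3·7H2O, MeOH, 0 °C; Luche conditions for 1,2-reduction of the enal) should return to the route at target 13.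

**Further compounds**
F1 | step 5 | 1-[(2R)-2-hydroxypropanoyl]pyrrolidine | C[C@@H](O)C(=O)N1CCCC1
F2 | step 5 | (E)-3-{3-(carboxymethyl)-5-methoxy-4-[(3,4,5-trimethoxybenzyl)oxy]phenyl}prop-2-enoic acid | OC(=O)/C=C/c1cc(CC(=O)O)c(OCc2cc(OC)c(OC)c(OC)c2)c(OC)c1
F3 | step 5 | (2R)-1-oxo-1-(pyrrolidin-1-yl)propan-2-yl (E)-3-{3-methoxy-5-[2-oxo-2-{[(2R)-1-oxo-1-(pyrrolidin-1-yl)propan-2-yl]oxy}ethyl]-4-[(3,4,5-trimethoxybenzyl)oxy]phenyl}prop-2-enoate (bis(lactamide) diester) | O=C(/C=C/c1cc(CC(=O)O[C@H](C)C(=O)N2CCCC2)c(OCc2cc(OC)c(OC)c(OC)c2)c(OC)c1)O[C@H](C)C(=O)N1CCCC1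
F4 | step 5 | (2R)-1-oxo-1-(pyrrolidin-1-yl)propan-2-yl (E)-3-{3-[1-diazo-2-oxo-2-{[(2R)-1-oxo-1-(pyrrolidin-1-yl)propan-2-yl]oxy}ethyl]-5-methoxy-4-[(3,4,5-trimethoxybenzyl)oxy]phenyl}prop-2-enoate (diazo bis(lactamide) diester) | O=C(/C=C/c1cc(C(=[N+]=[N-])C(=O)O[C@H](C)C(=O)N2CCCC2)c(OCc2cc(OC)c(OC)c(OC)c2)c(OC)c1)O[C@H](C)C(=O)N1CCCC1
F5 | step 5 | (2R)-1-oxo-1-(pyrrolidin-1-yl)propan-2-yl (2R,3R)-7-methoxy-5-[(E)-3-oxo-3-{[(2R)-1-oxo-1-(pyrrolidin-1-yl)propan-2-yl]oxy}prop-1-en-1-yl]-2-(3,4,5-trimethoxyphenyl)-2,3-dihydro-1-benzofuran-3-carboxylate (trans dihydrobenzofuran bis(lactamide) diester) | COc1cc([C@@H]2Oc3c(OC)cc(/C=C/C(=O)O[C@H](C)C(=O)N4CCCC4)cc3[C@H]2C(=O)O[C@H](C)C(=O)N2CCCC2)cc(OC)c1OC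
F6 | step 3 | methyl diazoacetate | COC(=O)C=[N+]=[N-]
F7 | step 6 | (E)-3-[(2R,3R)-3-(hydroxymethyl)-7-methoxy-2-(3,4,5-trimethoxyphenyl)-2,3-dihydro-1-benzofuran-5-yl]prop-2-en-1-ol (cis-diol) | COc1cc([C@@H]2Oc3c(OC)cc(/C=C/CO)cc3[C@@H]2CO)cc(OC)c1OC
F8 | step 6 | (2R,3S)-7-methoxy-5-[(E)-3-oxoprop-1-en-1-yl]-2-(3,4,5-trimethoxyphenyl)-2,3-dihydro-1-benzofuran-3-carbaldehyde (cis-dialdehyde) | COc1cc([C@@H]2Oc3c(OC)cc(/C=C/C=O)cc3[C@@H]2C=O)cc(OC)c1OC
F9 | step 6 | (2R,3R)-7-methoxy-5-[(E)-3-oxoprop-1-en-1-yl]-2-(3,4,5-trimethoxyphenyl)-2,3-dihydro-1-benzofuran-3-carbaldehyde (trans-dialdehyde) | COc1cc([C@@H]2Oc3c(OC)cc(/C=C/C=O)cc3[C@H]2C=O)cc(OC)c1OC
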